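**Plan**

- Cuts: the two C11=C12 double bonds (two-directional Horner–Wadsworth–Emmons olefination on the C10 trienedial core, using the C2 symmetry); then, in each C15 end group, the ring bond C1–C6, the C6–C7 bond (Sonogashira) and the C1–C2 bond (copper-catalysed coupling).
- Ring-forming event: 6-exo reductive Heck cyclisation of an acyclic (Z)-bromoenyne onto a 2-methylallyl group. It is possible because ring carbon C1, next to the alkyne-bearing sp2 carbon C6, is a CMe2 carbon: one methyl can be a =CH2 terminus that takes up palladium, has no β-hydrogen and is simply reduced.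
- Forward order: tartrate chiron → 2-methylallyl arm (C1, C2) and methyl ketone arm (C5) → 1,1-dibromoalkene (C6) → alkyne on C6 → ring closure → two C15 phosphonates joined to the C10 dial → desilylation.
- Stereochemistry: C3 and C4 (3S,4S, trans-diol) of each ring are C2 and C3 of natural L-tartaric acid, whose four carbons become ring carbons C2–C5; no stereocentre is made or touched afterwards.
- Double bonds: 9E from the E-enynol, 13E/15E/13'E from the all-E dial, 11E from the E-selective phosphonate olefination.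

Key step: step 13

Remark: compounds 1, 4 and 17 are taken as commercial; ring atoms carry carotenoid numbers (C1 = CMe2, C2 = CH2, C3/C4 = carbinol carbons, C5 = C(Me)=, C6 = ring carbon bearing the C7≡C8 alkyne).

**Route**

Step 1
Reactants: 1 (2E)-3-methylpent-2-en-4-yn-1-ol
Product: 2 (3E)-5-bromo-3-methylpent-3-en-1-yne
Conditions: PBr3 (0.4 equiv), pyridine (cat.), Et2O, −10 °C
Reagents that add atoms: phosphorus tribromide, BrP(Br)Br
Why: SN2 bromination of a primary allylic alcohol through its phosphite ester leaves the terminal alkyne untouched and keeps the E geometry of the trisubstituted double bond.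

Step 2
Reactants: 2 (3E)-5-bromo-3-methylpent-3-en-1-yne
Product: 3 diethyl [(2E)-3-methylpent-2-en-4-yn-1-yl]phosphonate
Conditions: P(OEt)3 (neat), 100 °C
Reagents that add atoms: triethyl phosphite, CCOP(OCC)OCC
Why: Michaelis–Arbuzov reaction of a reactive primary allylic bromide gives the allylic phosphonate, with loss of volatile bromoethane driving the reaction.

Step 3
Reactants: 4 [(4S,5S)-2,2-dimethyl-1,3-dioxolane-4,5-diyl]dimethanol (2,3-O-isopropylidene-L-threitol)
Product: 5 [(4S,5S)-5-({[tert-butyl(dimethyl)silyl]oxy}methyl)-2,2-dimethyl-1,3-dioxolan-4-yl]methanol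
Conditions: NaH (1.0 equiv), THF, 0 °C; then TBSCl (1.0 equiv), rt
Reagents that add atoms: tert-butyldimethylsilyl chloride, CC(C)(C)[Si](C)(C)Cl
Why: Monosilylation of a C2-symmetric diol through its monosodium alkoxide breaks the symmetry of the chiron, and since both hydroxyls are equivalent no regiochemical question arises.

Step 4
Reactants: 5 [(4S,5S)-5-({[tert-butyl(dimethyl)silyl]oxy}methyl)-2,2-dimethyl-1,3-dioxolan-4-yl]methanol
Product: 7 tert-butyl{[(4S,5S)-2,2-dimethyl-5-(2-methylprop-2-en-1-yl)-1,3-dioxolan-4-yl]methoxy}dimethylsilane, via primary triflate 6 (not isolated)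
Conditions: Tf2O, pyridine, CH2Cl2, −20 °C; crude 6, then CH2=C(CH3)MgBr, CuBr·SMe2 (10 mol %), THF/Et2O, −30 → 0 °C
Reagents that add atoms: trifluoromethanesulfonic anhydride, O=S(=O)(OS(=O)(=O)C(F)(F)F)C(F)(F)F (atoms present in 6 only); isopropenylmagnesium bromide, C=C(C)[Mg]Br
Why: Copper-catalysed SN2 coupling of a primary alkyl triflate with an alkenyl Grignard reagent is fast at low temperature, outruns β-alkoxy elimination and places the 2-methylallyl group (C1 with its future methyls) on C2 without touching the stereocentres.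

Step 5
Reactants: 7 tert-butyl{[(4S,5S)-2,2-dimethyl-5-(2-methylprop-2-en-1-yl)-1,3-dioxolan-4-yl]methoxy}dimethylsilane
Product: 8 [(4S,5S)-2,2-dimethyl-5-(2-methylprop-2-en-1-yl)-1,3-dioxolan-4-yl]methanol
Conditions: Bu4NF, THF, 0 °C → rt
Reagents that add atoms: none
Why: Fluoride cleaves the primary silyl ether and leaves the acetonide and the alkene untouched.

Step 6
Reactants: 8 [(4S,5S)-2,2-dimethyl-5-(2-methylprop-2-en-1-yl)-1,3-dioxolan-4-yl]methanol
Product: 9 (4R,5S)-2,2-dimethyl-5-(2-methylprop-2-en-1-yl)-1,3-dioxolane-4-carbaldehyde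
Conditions: Dess–Martin periodinane, CH2Cl2, rt
Reagents that add atoms: none
Why: Dess–Martin oxidation gives the α-alkoxy aldehyde under near-neutral conditions, and the trans-dioxolane is the thermodynamically favoured arrangement, so the α-centre (C4) is not at risk.

Step 7
Reactants: 9 (4R,5S)-2,2-dimethyl-5-(2-methylprop-2-en-1-yl)-1,3-dioxolane-4-carbaldehyde
Product: 10 1-[(4S,5S)-2,2-dimethyl-5-(2-methylprop-2-en-1-yl)-1,3-dioxolan-4-yl]ethan-1-ol (both carbinol epimers)
Conditions: MeMgBr, THF, −78 °C; aq NH4Cl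
Reagents that add atoms: methylmagnesium bromide, C[Mg]Br
Why: Grignard addition to the aldehyde installs the C5 methyl group, and the new carbinol centre is removed in the next step so its configuration is irrelevant.

Step 8
Reactants: 10 1-[(4S,5S)-2,2-dimethyl-5-(2-methylprop-2-en-1-yl)-1,3-dioxolan-4-yl]ethan-1-ol
Product: 11 1-[(4R,5S)-2,2-dimethyl-5-(2-methylprop-2-en-1-yl)-1,3-dioxolan-4-yl]ethan-1-one
Conditions: Dess–Martin periodinane, CH2Cl2, rt
Reagents that add atoms: none
Why: Dess–Martin oxidation of the secondary alcohol gives the methyl ketone, with the α-centre again held in the favoured trans-dioxolane.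

Step 9
Reactants: 11 1-[(4R,5S)-2,2-dimethyl-5-(2-methylprop-2-en-1-yl)-1,3-dioxolan-4-yl]ethan-1-one
Product: 12 (4S,5S)-4-(1,1-dibromoprop-1-en-2-yl)-2,2-dimethyl-5-(2-methylprop-2-en-1-yl)-1,3-dioxolane
Conditions: CBr4 (2 equiv), PPh3 (4 equiv), 2,6-lutidine (trace-acid scavenger), toluene, 80 °C
Reagents that add atoms: carbon tetrabromide, BrC(Br)(Br)Br
Why: Ramirez (Corey–Fuchs type) dibromoolefination with Ph3P=CBr2 formed in the flask converts the ketone, activated by its α-oxygen, into the 1,1-dibromoalkene that supplies C6 with two differentiable bromines.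

Step 10
Reactants: 12 (4S,5S)-4-(1,1-dibromoprop-1-en-2-yl)-2,2-dimethyl-5-(2-methylprop-2-en-1-yl)-1,3-dioxolane
Product: 13 (3S,4S)-1,1-dibromo-2,6-dimethylhepta-1,6-diene-3,4-diol
Conditions: AcOH/H2O (4:1), 50 °C
Reagents that add atoms: none
Why: Acid hydrolysis of the acetonide is placed here because the allylic C–O bond next to the electron-poor dibromoalkene cannot ionise and the isolated 1,1-disubstituted alkene is inert to aqueous acetic acid.

Step 11
Reactants: 13 (3S,4S)-1,1-dibromo-2,6-dimethylhepta-1,6-diene-3,4-diol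
Product: 14 (3S,4S)-1,1-dibromo-3,4-bis{[tert-butyl(dimethyl)silyl]oxy}-2,6-dimethylhepta-1,6-diene
Conditions: TBSOTf (2.5 equiv), 2,6-lutidine, CH2Cl2, 0 °C → rt
Reagents that add atoms: tert-butyldimethylsilyl trifluoromethanesulfonate, CC(C)(C)[Si](C)(C)OS(=O)(=O)C(F)(F)F
Why: A silyl triflate with a hindered pyridine base silylates both secondary hydroxyls, giving a diol protection that fluoride can remove at the polyene stage, where acid cannot be used.

Step 12
Reactants: 14 (3S,4S)-1,1-dibromo-3,4-bis{[tert-butyl(dimethyl)silyl]oxy}-2,6-dimethylhepta-1,6-diene and 3 diethyl [(2E)-3-methylpent-2-en-4-yn-1-yl]phosphonate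
Product: 15 diethyl [(2E,6Z,8S,9S)-6-bromo-8,9-bis{[tert-butyl(dimethyl)silyl]oxy}-3,7,11-trimethyldodeca-2,6,11-trien-4-yn-1-yl]phosphonate
Conditions: 3 (1.1 equiv), Pd(PPh3)4 (5 mol %), CuI (10 mol %), i-Pr2NH, benzene, rt
Reagents that add atoms: none
Why: Sonogashira coupling of a 1,1-dibromoalkene occurs at the less hindered bromide, here the one cis to methyl and trans to the bulky bis-silyloxy chain, which puts the alkyne on C6 and leaves the bromide cis to C4 as ring closure requires.

Step 13
Reactants: 15 diethyl [(2E,6Z,8S,9S)-6-bromo-8,9-bis{[tert-butyl(dimethyl)silyl]oxy}-3,7,11-trimethyldodeca-2,6,11-trien-4-yn-1-yl]phosphonate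
Product: 16 diethyl {(2E)-5-[(3S,4S)-3,4-bis{[tert-butyl(dimethyl)silyl]oxy}-2,6,6-trimethylcyclohex-1-en-1-yl]-3-methylpent-2-en-4-yn-1-yl}phosphonate
Conditions: Pd(OAc)2 (10 mol %), PPh3 (25 mol %), HCO2Na (1.5 equiv, added in portions), Et4NCl, DMF, 80 °C
Reagents that add atoms: none
Why: Zerovalent palladium inserts into the one remaining C–Br bond, which lies cis to the oxygenated chain, and the alkenylpalladium adds syn across the 2-methylallyl double bond with carbon going to the disubstituted alkene carbon, so that the C6–C1 ring bond and the quaternary C1 arise together; the resulting CH2–Pd has no β-hydrogen, exchanges bromide for formate, loses CO2 and reductively eliminates C–H to leave the second methyl of the CMe2 group. The closest known reaction type is the formate-terminated (reductive) intramolecular Heck cyclisation of alkenyl halides onto 1,1-disubstituted alkenes (cyclisation with hydride capture). The cyclohexene ring closes in the 6-exo-trig mode. No new stereocentre is formed, since C1 becomes a CMe2 carbon, and the (3S,4S) centres on the tether are spectators. The step needs 6-exo over 7-endo closure, ring closure before hydride capture of the alkenylpalladium, and no reinsertion of the neopentyl-type palladium alkyl; these should be secured by the exo preference of carbopalladation at this tether length, the slow feed of sparingly soluble formate, and the tetrasubstituted new ring alkene, which blocks 3-exo return, while the C–Br bond fixes the site and the alkyne on the same carbon cannot be reached.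

Step 14
Reactants: 16 diethyl {(2E)-5-[(3S,4S)-3,4-bis{[tert-butyl(dimethyl)silyl]oxy}-2,6,6-trimethylcyclohex-1-en-1-yl]-3-methylpent-2-en-4-yn-1-yl}phosphonate (2.2 equiv) and 17 (2E,4E,6E)-2,7-dimethylocta-2,4,6-trienedial
Product: 18 (3S,4S,3'S,4'S)-3,4,3',4'-tetrakis{[tert-butyl(dimethyl)silyl]oxy}-7,8,7',8'-tetradehydro-β,β-carotene (all-E)
Conditions: NaN(SiMe3)2 (2.2 equiv), THF, −78 °C; then 17 (1.0 equiv), −78 → 0 °C, dark, argon
Reagents that add atoms: none
Why: Two-fold Horner–Wadsworth–Emmons olefination of the symmetric trienedial with the allylic phosphonate anion forms both C11=C12 double bonds at once, and the reversible addition of the stabilised anion should favour the E geometry at each new disubstituted double bond.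

Step 15
Reactants: 18 (3S,4S,3'S,4'S)-3,4,3',4'-tetrakis{[tert-butyl(dimethyl)silyl]oxy}-7,8,7',8'-tetradehydro-β,β-carotene
Product: 19 (3S,4S,3'S,4'S)-7,8,7',8'-tetradehydro-β,β-carotene-3,4,3',4'-tetrol (CNP0283832.1)
Conditions: Bu4NF (6 equiv), THF, rt, dark, argon
Reagents that add atoms: none
Why: Fluoride cleaves the four silyl ethers under non-acidic conditions that leave the acid-sensitive allylic C4–O bonds and the polyene geometry untouched, so the centres carried from tartrate appear unchanged.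

**Compound list**

1 | (2E)-3-methylpent-2-en-4-yn-1-ol | C#C/C(C)=C/CO | starting material
2 | (3E)-5-bromo-3-methylpent-3-en-1-yne | C#C/C(C)=C/CBr | intermediate
3 | diethyl [(2E)-3-methylpent-2-en-4-yn-1-yl]phosphonate | C#C/C(C)=C/CP(=O)(OCC)OCC | intermediate
4 | [(4S,5S)-2,2-dimethyl-1,3-dioxolane-4,5-diyl]dimethanol | OC[C@@H]1OC(C)(C)O[C@H]1CO | starting material
5 | [(4S,5S)-5-({[tert-butyl(dimethyl)silyl]oxy}methyl)-2,2-dimethyl-1,3-dioxolan-4-yl]methanol | OC[C@@H]1OC(C)(C)O[C@H]1CO[Si](C)(C)C(C)(C)C | intermediate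
6 | [(4S,5S)-5-({[tert-butyl(dimethyl)silyl]oxy}methyl)-2,2-dimethyl-1,3-dioxolan-4-yl]methyl trifluoromethanesulfonate (not isolated) | O=S(=O)(OC[C@@H]1OC(C)(C)O[C@H]1CO[Si](C)(C)C(C)(C)C)C(F)(F)F | intermediate
7 | tert-butyl{[(4S,5S)-2,2-dimethyl-5-(2-methylprop-2-en-1-yl)-1,3-dioxolan-4-yl]methoxy}dimethylsilane | C=C(C)C[C@@H]1OC(C)(C)O[C@H]1CO[Si](C)(C)C(C)(C)C | intermediate
8 | [(4S,5S)-2,2-dimethyl-5-(2-methylprop-2-en-1-yl)-1,3-dioxolan-4-yl]methanol | C=C(C)C[C@@H]1OC(C)(C)O[C@H]1CO | intermediate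
9 | (4R,5S)-2,2-dimethyl-5-(2-methylprop-2-en-1-yl)-1,3-dioxolane-4-carbaldehyde | C=C(C)C[C@@H]1OC(C)(C)O[C@H]1C=O | intermediate
10 | 1-[(4S,5S)-2,2-dimethyl-5-(2-methylprop-2-en-1-yl)-1,3-dioxolan-4-yl]ethan-1-ol (both carbinol epimers) | C=C(C)C[C@@H]1OC(C)(C)O[C@H]1C(C)O | intermediate
11 | 1-[(4R,5S)-2,2-dimethyl-5-(2-methylprop-2-en-1-yl)-1,3-dioxolan-4-yl]ethan-1-one | C=C(C)C[C@@H]1OC(C)(C)O[C@H]1C(C)=O | intermediate
12 | (4S,5S)-4-(1,1-dibromoprop-1-en-2-yl)-2,2-dimethyl-5-(2-methylprop-2-en-1-yl)-1,3-dioxolane | C=C(C)C[C@@H]1OC(C)(C)O[C@H]1C(C)=C(Br)Br | intermediate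
13 | (3S,4S)-1,1-dibromo-2,6-dimethylhepta-1,6-diene-3,4-diol | C=C(C)C[C@H](O)[C@@H](O)C(C)=C(Br)Br | intermediate
14 | (3S,4S)-1,1-dibromo-3,4-bis{[tert-butyl(dimethyl)silyl]oxy}-2,6-dimethylhepta-1,6-diene | C=C(C)C[C@H](O[Si](C)(C)C(C)(C)C)[C@@H](O[Si](C)(C)C(C)(C)C)C(C)=C(Br)Br | intermediate
15 | diethyl [(2E,6Z,8S,9S)-6-bromo-8,9-bis{[tert-butyl(dimethyl)silyl]oxy}-3,7,11-trimethyldodeca-2,6,11-trien-4-yn-1-yl]phosphonate | C=C(C)C[C@H](O[Si](C)(C)C(C)(C)C)[C@@H](O[Si](C)(C)C(C)(C)C)/C(C)=C(\Br)C#C/C(C)=C/CP(=O)(OCC)OCC | intermediate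
16 | diethyl {(2E)-5-[(3S,4S)-3,4-bis{[tert-butyl(dimethyl)silyl]oxy}-2,6,6-trimethylcyclohex-1-en-1-yl]-3-methylpent-2-en-4-yn-1-yl}phosphonate | CC1=C(C#C/C(C)=C/CP(=O)(OCC)OCC)C(C)(C)C[C@H](O[Si](C)(C)C(C)(C)C)[C@H]1O[Si](C)(C)C(C)(C)C | intermediate
17 | (2E,4E,6E)-2,7-dimethylocta-2,4,6-trienedial | O=C/C(C)=C/C=C/C=C(C)/C=O | starting material
18 | (3S,4S,3'S,4'S)-3,4,3',4'-tetrakis{[tert-butyl(dimethyl)silyl]oxy}-7,8,7',8'-tetradehydro-β,β-carotene | CC1=C(C#C/C(C)=C/C=C/C(C)=C/C=C/C=C(C)/C=C/C=C(\C)C#CC2=C(C)[C@H](O[Si](C)(C)C(C)(C)C)[C@@H](O[Si](C)(C)C(C)(C)C)CC2(C)C)C(C)(C)C[C@H](O[Si](C)(C)C(C)(C)C)[C@H]1O[Si](C)(C)C(C)(C)C | intermediate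
19 | (3S,4S,3'S,4'S)-7,8,7',8'-tetradehydro-β,β-carotene-3,4,3',4'-tetrol | CC1=C(C#C/C(C)=C/C=C/C(C)=C/C=C/C=C(C)/C=C/C=C(\C)C#CC2=C(C)[C@H](O)[C@@H](O)CC2(C)C)C(C)(C)C[C@H](O)[C@H]1O | target

**Step count**

Total step count: 15. Longest linear sequence: 13 steps (steps 3–15, from 4 to 19); steps 1–2 form the side branch.

**Steps most likely to fail**

1. Step 13. The alkenylpalladium may be reduced by formate before it closes the ring, or the neopentyl-type palladium alkyl may close in the 7-endo sense or rearrange. The fallback sets out from 14 and returns at 16. Cobalt-catalysed Markovnikov hydrobromination of the 2-methylallyl group (Co(acac)2, t-BuOOH, Et3SiH, TsBr) should give the tertiary bromide (3S,4S)-1,1,6-tribromo-3,4-bis{[tert-butyl(dimethyl)silyl]oxy}-2,6-dimethylhept-1-ene F1. Sonogashira coupling with 3 under the conditions of step 12 should give diethyl [(2E,6Z,8S,9S)-6,11-dibromo-8,9-bis{[tert-butyl(dimethyl)silyl]oxy}-3,7,11-trimethyldodeca-2,6-dien-4-yn-1-yl]phosphonate F2. A nickel-catalysed reductive cross-electrophile cyclisation (NiBr2(dme), pyridine-type ligand, MgCl2, Mn powder, DMA) then joins the alkenyl bromide carbon to the tertiary carbon through a tertiary radical captured at nickel and gives 16.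

2. Step 12. Oxidative addition may occur at the wrong bromide or at both, giving the regioisomeric or doubly coupled enyne. The fallback sets out from 14 and returns at 16, with the order of the two palladium steps reversed. The reductive Heck cyclisation is run on the gem-dibromoalkene itself (Pd(OAc)2, P(t-Bu)3, HCO2Na fed slowly, DMF, 80 °C). Only the bromide cis to the oxygenated chain can reach the 2-methylallyl group, so the tether makes the choice and the product should be {[(1S,2S)-4-bromo-3,5,5-trimethylcyclohex-3-ene-1,2-diyl]bis(oxy)}bis[tert-butyl(dimethyl)silane] F3. Sonogashira coupling of this hindered cyclic bromide with 3 (PdCl2(PhCN)2, P(t-Bu)3, CuI, i-Pr2NH, dioxane) then gives 16.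

3. Step 9. Olefination of the hindered α-alkoxy methyl ketone may be slow, with enolisation or loss of the acetonide through traces of HBr. The fallback sets out from 11 and returns at 12. Wittig bromomethylenation with the more reactive ylide from (bromomethyl)triphenylphosphonium bromide and KOt-Bu (THF, −78 °C → rt) should give (4S,5S)-4-(1-bromoprop-1-en-2-yl)-2,2-dimethyl-5-(2-methylprop-2-en-1-yl)-1,3-dioxolane F4, whose E/Z ratio is irrelevant. Deprotonation of its vinylic C–H geminal to bromine with lithium 2,2,6,6-tetramethylpiperidide (THF, −100 °C) and quenching of the α-bromoalkenyllithium with BrCCl2CCl2Br gives 12.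

**Further compounds**

F1 | step 13 | (3S,4S)-1,1,6-tribromo-3,4-bis{[tert-butyl(dimethyl)silyl]oxy}-2,6-dimethylhept-1-ene | CC(C)(Br)C[C@H](O[Si](C)(C)C(C)(C)C)[C@@H](O[Si](C)(C)C(C)(C)C)C(C)=C(Br)Br
F2 | step 13 | diethyl [(2E,6Z,8S,9S)-6,11-dibromo-8,9-bis{[tert-butyl(dimethyl)silyl]oxy}-3,7,11-trimethyldodeca-2,6-dien-4-yn-1-yl]phosphonate | CC(C)(Br)C[C@H](O[Si](C)(C)C(C)(C)C)[C@@H](O[Si](C)(C)C(C)(C)C)/C(C)=C(\Br)C#C/C(C)=C/CP(=O)(OCC)OCC
F3 | step 12 | {[(1S,2S)-4-bromo-3,5,5-trimethylcyclohex-3-ene-1,2-diyl]bis(oxy)}bis[tert-butyl(dimethyl)silane] | CC1=C(Br)C(C)(C)C[C@H](O[Si](C)(C)C(C)(C)C)[C@H]1O[Si](C)(C)C(C)(C)C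
F4 | step 9 | (4S,5S)-4-(1-bromoprop-1-en-2-yl)-2,2-dimethyl-5-(2-methylprop-2-en-1-yl)-1,3-dioxolane (E/Z mixture) | C=C(C)C[C@@H]1OC(C)(C)O[C@H]1C(C)=CBr
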